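## The problem

The target is a dearomatised acylphloroglucinol. Ring A (C4a, C5, C6, C7, C8, C8a) is an enolised cyclohexadiene-dione fused along C4a–C8a to a 2,2-dimethyldihydropyranone (ring B), and every ring-A carbon is substituted. C6 is a quaternary stereocentre carrying a prenyl group and a (trans-2-isopropenyl-3,3-dimethylcyclobutyl)methyl group. C8 carries a hexanoic acid chain through its C3, a second, isolated stereocentre.

The four stereocentres fall into three groups that cannot control one another. On the cyclobutane, C2' has to be set absolutely, and C1' can then be brought trans by equilibration next to a carbonyl group. The side-chain centre needs reagent control. C6 sits on a flat ring far from the others, so only a chiral catalyst can bias it.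

The molecule will not survive rough treatment. Acid protonates the isopropenyl group on the strained ring (cyclobutylcarbinyl cation, ring expansion) and closes the prenyl group onto the enol. Strong base opens ring B by retro-oxa-Michael reaction and can reclose it on the other oxygen.

The feature that invites the key step is this: without the C6 prenyl group, ring A is a 1,3,5-trioxygenated benzene in which oxygen and carbon substituents alternate and C4a is the only unsubstituted carbon. A cyclobutenone (C4a, C5, C6 and the C8a carbonyl) and a siloxyalkyne (C7, C8) write that pattern directly. Only the former carbonyl oxygen emerges free, at C8a, which is where ring B must be attached.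

## Retrosynthesis

**Prenyl group and ester (42 ⇒ 40 ⇒ 38).** The acid 42 is taken back to its tert-butyl ester 40, and the C6–prenyl bond is cut, with carbonate 39 as prenyl source. Cutting the prenyl group rather than the cyclobutylmethyl group is preferred because a π-allyl electrophile alkylates a hindered, doubly activated ring carbon readily, whereas displacement on the β-branched iodide 11 would not. The precursor 38 is aromatic, has no quaternary centre, and keeps three stereocentres, all in side chains. The forward step must choose C6 over C8, carbon over oxygen, the unbranched allyl terminus, and one face of a planar nucleophile; the last is asked of a chiral palladium catalyst.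

**Ring B (38 ⇒ 37 ⇒ 35 ⇒ 33 + 34).** Ring B is cut at O1–C2 and C4–C4a, which removes a 3-methylbut-2-enoyl unit (acid chloride 34). An acid-mediated Friedel–Crafts acylation would destroy the isopropenylcyclobutane, so the acyl group is first placed on the free O8a of phenol 33 (ester 35) and moved to C4a by light. C4a is the only open ring position, and the silyl ether on O5 allows only O8a to close the ring. Both silyl ethers of 37 then fall to fluoride. The forward reactions must be neutral or weakly basic throughout.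

**Ring A (33 ⇒ 17 + 28).** Three bonds are cut: C8–C8a, C6–C7 and C4a–C8a. This divides the fully substituted ring into cyclobutenone 17 and siloxyalkyne 28. Stepwise substitution of a phloroglucinol would have to distinguish three similar oxygens and three similar carbons; here every position follows from the connectivity of the partners. Both fragments are small and carry all their stereocentres. The forward reaction must run under neutral heat with regioselective ketene–alkyne union.

**Cyclobutenone (17 ⇒ 15 + 16; 15 ⇒ 13 ⇒ 11 + 12; 11 ⇒ 10 ⇒ 9).** The four-membered enone is the adduct of ketene 16 and siloxyalkyne 15. Carrying O5 as a silyl rather than an alkyl ether avoids a late dealkylation that the molecule would not tolerate. Alkyne 15 comes from terminal alkyne 13 by oxidation at the acetylide carbon. Alkyne 13 comes from iodide 11 and acetylide 12, and 11 from ester 9 by reduction and iodination. Each step is a standard functional-group change on a robust hydrocarbon.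

**Cyclobutane stereocentres (9 ⇒ 7 ⇒ 6 ⇒ 4 + 5; 4 ⇒ 1 + 2).** The C2'–isopropenyl bond is cut. The cis amide 6 comes from the achiral, commercial acid 1 by amide-directed cleavage of one of two enantiotopic methylene C–H bonds and coupling with boronate 5. Building the ring by cycloaddition or ring contraction would be longer. The forward step has to set C2'; C1' is then corrected by epimerisation when the auxiliary is exchanged for a methyl ester (7 to 9).

**Siloxyalkyne (28 ⇒ 26 ⇒ 24 + 25; 24 ⇒ 23 ⇒ 22 ⇒ 20 + 21; 20 ⇒ 18 + 19).** The ynol ether is made from terminal alkyne 26, which comes from aldehyde 24 by one-carbon homologation with 25. The stereocentre is set by auxiliary-controlled alkylation of imide 20 with bromoacetate 21. This sequence is known on exactly this substrate up to alcohol 23. A homologation of a diester with excess butyllithium would be shorter but would endanger the tert-butyl ester.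

## Roads not taken

**Alternative 1:** The cyclobutane is cut across C1'–C2' and C3'–C4', back to the allyl ether A1 of an enantiopure secondary allylic alcohol. Irradiating A1 in the presence of CuOTf (monovalent copper) would close the four-membered ring and a temporary oxolane in one step, giving bicyclic ether A2 with the methyl group exo.
- Merits: the ring is formed from an acyclic diene, the configuration is relayed from a cheap carbinol centre, and C1' arrives with the correct sense.
- Weak points: the ring fusion is necessarily cis, so C2' has to be inverted later. The carbinol carbon lacks one carbon of the isopropenyl group, so an ether cleavage, an oxidation, an epimerisation and a methylenation must follow. The trisubstituted alkene binds copper weakly.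
- Comparison: this road needs roughly twice as many steps to reach alcohol 10. Its stereochemical relay is more predictable than the ligand-controlled C–H alkenylation of step 2. Against that the chosen plan sets a commercial four-membered ring and one catalytic step that installs both the group and its configuration.

**Alternative 2:** The C1'–C4' bond is cut, leading back to diazocyclopentanone A3. Photolysis in methanol would expel nitrogen, shift the ring methylene to the carbene carbon and give ester A4, which is identical with ester 9.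
- Merits: C2' would be set by a well-understood asymmetric conjugate addition to a five-membered enone, the ring contraction is dependable, and the trans isomer follows by equilibration.
- Weak points: the conjugate addition occurs next to a quaternary carbon, the diazo transfer must be regioselective, and a diazo compound and a photolysis are added.
- Comparison: the step count to the common ester is about the same, and the stereochemical outcome is arguably more secure than in step 2. The chosen plan sets against it a bought ring and one fewer ring-forming operation. This road is kept as the fallback for step 2.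

**Alternative 3:** Ring A is cut at C4a–C5. A keto ester A5 with the C6 quaternary carbon already in place would be deprotonated at the future C8 methylene, and the C4a terminus of the extended enolate would attack the methyl ester to give A6, the target without its acid chain.
- Merits: this is better than the chosen plan in one respect. C6 is made on an open-chain β-keto ester, where asymmetric allylation is strong, so the late facial problem of step 20 disappears.
- Weak points: the hexanoic acid chain must then be added at C8 by conjugate addition, which creates the side-chain stereocentre under remote control only. The Claisen closure needs γ-reactivity of an extended enolate, and the α,α-disubstituted β-keto ester is prone to retro-Claisen cleavage.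
- Comparison: the two plans exchange one poorly controlled centre for another. The chosen plan presets the side-chain centre with an auxiliary and leaves C6 to a catalyst acting on a prochiral nucleophile in a well-known reaction class, with separable diastereomers as the worst case.

Key step: step 16

## Route

Remark: O5 is carried as a triisopropylsilyl ether, not a methyl ether, so that the cyclobutenone is the ketene adduct of a second siloxyalkyne and both ring-A ethers are later removed together by fluoride.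

Remark: in the ligand-controlled step 2 the ligand antipode is assumed to be the one that gives the drawn isomer; the mirror-image ligand is used if the sense of induction proves opposite. In step 20 the enantiomer of the ligand is chosen so that 40 is formed.

Step 1
Reactants: 1 3,3-dimethylcyclobutane-1-carboxylic acid; 2 2,3,5,6-tetrafluoro-4-(trifluoromethyl)aniline
Product: 4 N-[2,3,5,6-tetrafluoro-4-(trifluoromethyl)phenyl]-3,3-dimethylcyclobutane-1-carboxamide, via acid chloride 3 (not isolated)
Conditions: (COCl)2, DMF (cat.), CH2Cl2, 0 °C → rt; then 2, toluene, 110 °C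
Reagents that add atoms: none
Why: Acylation of the weakly nucleophilic aniline by the acid chloride; the acidic N-aryl amide is the directing group for step 2.

Step 2
Reactants: 4 N-aryl amide; 5 4,4,5,5-tetramethyl-2-(prop-1-en-2-yl)-1,3,2-dioxaborolane
Product: 6 (1S,2R)-3,3-dimethyl-2-(prop-1-en-2-yl)-N-[2,3,5,6-tetrafluoro-4-(trifluoromethyl)phenyl]cyclobutane-1-carboxamide
Conditions: Pd(OAc)2 (10 mol %), chiral N-acetyl aminomethyl-oxazoline ligand (20 mol %), Ag2CO3, Na2CO3, 1,4-benzoquinone, H2O, t-AmylOH, 70 °C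
Reagents that add atoms: none
Why: Amide-directed enantioselective β-C(sp3)–H alkenylation of a cyclobutanecarboxamide with an alkenyl boronate: divalent palladium bound to the chiral ligand cleaves one of the two enantiotopic cis methylene C–H bonds, and transmetalation and reductive elimination place the isopropenyl group cis to the amide. This sets C2' (R); the zerovalent palladium formed is reoxidised by Ag2CO3.

Step 3
Reactants: 6 cis amide
Product: 7 tert-butyl N-[(1S,2R)-3,3-dimethyl-2-(prop-1-en-2-yl)cyclobutane-1-carbonyl]-N-[2,3,5,6-tetrafluoro-4-(trifluoromethyl)phenyl]carbamate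
Conditions: Boc2O, DMAP, MeCN, rt
Reagents that add atoms: di-tert-butyl dicarbonate, CC(C)(C)OC(=O)OC(=O)OC(C)(C)C
Why: N-Acylation of the acidic anilide gives a twisted imide whose acyl group can be removed by alkoxide without acid, which the isopropenylcyclobutane would not tolerate.

Step 4
Reactants: 7 N-Boc amide
Product: 9 methyl (1R,2R)-3,3-dimethyl-2-(prop-1-en-2-yl)cyclobutane-1-carboxylate, via cis methyl ester 8 (not isolated)
Conditions: NaOMe, MeOH, 0 °C → 60 °C
Reagents that add atoms: sodium methoxide, [Na+].[O-]C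
Why: Methoxide cleaves the activated imide at the acyl carbon and then equilibrates C1' through the ester enolate to the trans isomer, which avoids the cis isopropenyl group; C2' is not acidic and keeps its configuration.

Step 5
Reactants: 9 trans methyl ester
Product: 10 [(1R,2R)-3,3-dimethyl-2-(prop-1-en-2-yl)cyclobutyl]methanol
Conditions: LiAlH4, Et2O, 0 °C
Reagents that add atoms: none
Why: Hydride reduction of the ester; no centre is touched (the change of the C1' descriptor from here on reflects ligand priorities only).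

Step 6
Reactants: 10 alcohol
Product: 11 (2R,3R)-3-(iodomethyl)-1,1-dimethyl-2-(prop-1-en-2-yl)cyclobutane
Conditions: I2, PPh3, imidazole, CH2Cl2, 0 °C → rt
Reagents that add atoms: iodine, II
Why: Appel iodination by SN2 displacement of the oxyphosphonium ion; no cation is formed, so the cyclobutylcarbinyl system does not rearrange.

Step 7
Reactants: 11 iodide; 12 lithium acetylide–ethane-1,2-diamine complex
Product: 13 (2R,3R)-1,1-dimethyl-2-(prop-1-en-2-yl)-3-(prop-2-yn-1-yl)cyclobutane
Conditions: LiC≡CH·H2NCH2CH2NH2, DMSO, rt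
Reagents that add atoms: none
Why: SN2 alkylation of acetylide by the primary iodide in a dipolar aprotic solvent.

Step 8
Reactants: 13 terminal alkyne
Product: 15 ({3-[(1S,2R)-3,3-dimethyl-2-(prop-1-en-2-yl)cyclobutyl]prop-1-yn-1-yl}oxy)tri(propan-2-yl)silane, via lithium ynolate 14 (not isolated)
Conditions: LiN(SiMe3)2, THF, −78 °C; t-BuOOLi (from t-BuOOH and LiN(SiMe3)2), −78 → 0 °C; i-Pr3SiOTf, −78 → 0 °C
Reagents that add atoms: tert-butyl hydroperoxide, CC(C)(C)OO; triisopropylsilyl trifluoromethanesulfonate, CC(C)[Si](C(C)C)(C(C)C)OS(=O)(=O)C(F)(F)F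
Why: The lithium acetylide is oxidised by electrophilic oxygen transfer from lithium tert-butyl peroxide to the ynolate, which the bulky silyl triflate traps on oxygen; this is the known route from terminal alkynes to siloxyalkynes.

Step 9
Reactants: 15 siloxyalkyne; 16 ketene
Product: 17 2-{[(1S,2R)-3,3-dimethyl-2-(prop-1-en-2-yl)cyclobutyl]methyl}-3-{[tri(propan-2-yl)silyl]oxy}cyclobut-2-en-1-one
Conditions: 16 (gas, from acetone pyrolysis), CH2Cl2, 0 °C → rt
Reagents that add atoms: none
Why: [2+2] Cycloaddition of ketene with the electron-rich ynol ether; the alkyne carbon β to oxygen attacks the ketene carbonyl carbon, so the alkyl group ends at C2 and the siloxy group at C3 of the cyclobutenone.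

Step 10
Reactants: 18 (4S)-4-benzyl-1,3-oxazolidin-2-one; 19 pentanoyl chloride
Product: 20 (4S)-4-benzyl-3-pentanoyl-1,3-oxazolidin-2-one
Conditions: n-BuLi, THF, −78 °C; then 19
Reagents that add atoms: none
Why: N-Acylation of the lithiated auxiliary.

Step 11
Reactants: 20 imide; 21 tert-butyl bromoacetate
Product: 22 tert-butyl (3R)-3-[(4S)-4-benzyl-2-oxo-1,3-oxazolidine-3-carbonyl]hexanoate
Conditions: NaN(SiMe3)2, THF, −78 °C; then 21, −78 → −40 °C
Reagents that add atoms: none
Why: Evans alkylation: the chelated Z-enolate is alkylated on the face opposite the benzyl group, which sets the side-chain centre (R); this transformation is known on this very imide.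

Step 12
Reactants: 22 alkylated imide
Product: 23 tert-butyl (3R)-3-(hydroxymethyl)hexanoate
Conditions: LiBH4, H2O (1 equiv), Et2O, 0 °C
Reagents that add atoms: none
Why: Borohydride reduces the activated imide carbonyl and spares the tert-butyl ester; a cold, non-acidic work-up avoids lactonisation, and the auxiliary 18 is recovered.

Step 13
Reactants: 23 hydroxy ester
Product: 24 tert-butyl (3R)-3-formylhexanoate
Conditions: Dess–Martin periodinane, NaHCO3, CH2Cl2, 0 °C → rt
Reagents that add atoms: none
Why: Buffered hypervalent-iodine oxidation gives the α-branched aldehyde without epimerisation; it is used at once.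

Step 14
Reactants: 24 aldehyde; 25 dimethyl (1-diazo-2-oxopropyl)phosphonate
Product: 26 tert-butyl (3R)-3-ethynylhexanoate
Conditions: K2CO3, MeOH, 0 °C → rt
Reagents that add atoms: none
Why: Seyferth–Gilbert homologation in the Ohira–Bestmann form: the diazomethylphosphonate anion made in situ converts the aldehyde to the alkyne through a vinylidene carbene; the mild carbonate base at low temperature limits α-epimerisation.

Step 15
Reactants: 26 alkynyl ester
Product: 28 tert-butyl (3R)-3-propyl-5-{[tri(propan-2-yl)silyl]oxy}pent-4-ynoate, via lithium ynolate 27 (not isolated)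
Conditions: LiN(SiMe3)2 (1.0 equiv), THF, −78 °C; t-BuOOLi, −78 → 0 °C; i-Pr3SiOTf, −78 → 0 °C
Reagents that add atoms: tert-butyl hydroperoxide, CC(C)(C)OO; triisopropylsilyl trifluoromethanesulfonate, CC(C)[Si](C(C)C)(C(C)C)OS(=O)(=O)C(F)(F)F
Why: Same acetylide oxidation and O-silylation as in step 8; one equivalent of amide base at −78 °C removes the alkyne proton in preference to the α-protons of the hindered tert-butyl ester, and the stereocentre is not acidic.

Step 16
Reactants: 17 siloxycyclobutenone; 28 siloxyalkyne (slight excess)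
Product: 33 tert-butyl (3R)-3-[3-{[(1S,2R)-3,3-dimethyl-2-(prop-1-en-2-yl)cyclobutyl]methyl}-6-hydroxy-2,4-bis{[tri(propan-2-yl)silyl]oxy}phenyl]hexanoate, via vinylketene 29 (not isolated), via 4-vinylcyclobutenone 30 (not isolated), via dienylketene 31 (not isolated), via cyclohexadienone 32 (not isolated)
Conditions: toluene (0.3 M), 110 °C, sealed tube
Reagents that add atoms: none
Why: Heating opens 17 by 4π electrocyclic cleavage of the C(=O)–CH2 bond to vinylketene 29. The ynol ether 28, polarised so that its side-chain-bearing carbon is the nucleophile, adds to the ketene in a [2+2] cycloaddition: that carbon bonds to the ketene carbonyl carbon (C8–C8a) and the siloxy carbon to the ketene α-carbon (C6–C7), giving 30. A second 4π opening gives dienylketene 31, whose 6π electrocyclisation joins the methylene terminus to the ketene carbon (C4a–C8a) and closes ring A as cyclohexadienone 32, which enolises to phenol 33. The closest known reaction is the thermal cyclobutenone–siloxyalkyne benzannulation (Danheiser benzannulation) giving resorcinol monosilyl ethers; here the cyclobutenone carries a third oxygen. No stereocentre is formed: the quaternary carbon of 30 is flattened again on ring opening, and the cyclobutane and side-chain centres are not acidic under neutral heating. The step needs regioselectivity in the [2+2] union, secured by the polarisation of the ynol ether, and chemoselectivity of the ketene for the alkyne over its own isopropenyl group, secured by the trans ring geometry (an intramolecular adduct would be a trans-fused bicycle) and by the far higher nucleophilicity of the ynol ether. Only the former ketene oxygen emerges unprotected, so O8a is the single free hydroxyl, and the slight excess of 28 keeps the phenol from being acylated by vinylketene.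

Step 17
Reactants: 33 phenol; 34 3-methylbut-2-enoyl chloride
Product: 35 tert-butyl (3R)-3-[3-{[(1S,2R)-3,3-dimethyl-2-(prop-1-en-2-yl)cyclobutyl]methyl}-6-[(3-methylbut-2-enoyl)oxy]-2,4-bis{[tri(propan-2-yl)silyl]oxy}phenyl]hexanoate
Conditions: NaH, THF, 0 °C; then 34, 0 °C → rt
Reagents that add atoms: none
Why: O-Acylation of the sodium phenoxide; working without an amine base avoids deconjugation of the acid chloride through its vinylketene.

Step 18
Reactants: 35 aryl 3-methylbut-2-enoate
Product: 37 tert-butyl (3R)-3-[6-{[(1S,2R)-3,3-dimethyl-2-(prop-1-en-2-yl)cyclobutyl]methyl}-2,2-dimethyl-4-oxo-5,7-bis{[tri(propan-2-yl)silyl]oxy}-3,4-dihydro-2H-chromen-8-yl]hexanoate, via hydroxyaryl enone 36 (not isolated)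
Conditions: hν (254 nm), degassed cyclohexane, rt; then DBU (cat.), CH2Cl2, rt
Reagents that add atoms: none
Why: Photo-Fries rearrangement: homolysis of the aryl ester in the solvent cage and recombination at C4a, the only free ortho or para carbon, gives enone 36. The amine base then closes ring B by 6-endo oxa-Michael addition of the free O8a hydroxyl (known route from aryl 3-methylbut-2-enoates to 2,2-dimethylchroman-4-ones); O5 is still silylated, so only one mode of closure exists.

Step 19
Reactants: 37 bis-silyl chromanone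
Product: 38 tert-butyl (3R)-3-[6-{[(1S,2R)-3,3-dimethyl-2-(prop-1-en-2-yl)cyclobutyl]methyl}-5,7-dihydroxy-2,2-dimethyl-4-oxo-3,4-dihydro-2H-chromen-8-yl]hexanoate
Conditions: Bu4NF, AcOH, THF, 0 °C → rt
Reagents that add atoms: none
Why: Fluoride cleaves both aryl silyl ethers; acetic acid buffers the phenoxides, so ring B does not open and reclose on O5.

Step 20
Reactants: 38 dihydroxychromanone; 39 tert-butyl 3-methylbut-2-en-1-yl carbonate
Product: 40 tert-butyl (3R)-3-[(6R)-6-{[(1S,2R)-3,3-dimethyl-2-(prop-1-en-2-yl)cyclobutyl]methyl}-5-hydroxy-2,2-dimethyl-6-(3-methylbut-2-en-1-yl)-4,7-dioxo-3,4,6,7-tetrahydro-2H-chromen-8-yl]hexanoate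
Conditions: Pd2(dba)3 (2.5 mol %), trans-N,N'-bis[2-(diphenylphosphanyl)benzoyl]cyclohexane-1,2-diamine (7.5 mol %, the enantiomer that leads to the 6R isomer), THF, 0 °C → rt
Reagents that add atoms: none
Why: Tsuji–Trost dearomative C-prenylation: zerovalent palladium ionises the carbonate, the tert-butoxide released deprotonates O7–H, and the phenoxide attacks the unsubstituted allyl terminus through C6, which is less hindered than C8 and gives the hydrogen-bonded enol triketone; O-allylation is reversible under the catalyst. The chiral diphosphine differentiates the two faces of the planar nucleophile and sets C6 (R); the C6 epimer is a diastereomer and separable.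

Step 21
Reactants: 40 tert-butyl ester
Product: 42 (3R)-3-[(6R)-6-{[(1S,2R)-3,3-dimethyl-2-(prop-1-en-2-yl)cyclobutyl]methyl}-5-hydroxy-2,2-dimethyl-6-(3-methylbut-2-en-1-yl)-4,7-dioxo-3,4,6,7-tetrahydro-2H-chromen-8-yl]hexanoic acid, via bis(trimethylsilyl) derivative 41 (not isolated)
Conditions: Me3SiOTf, 2,6-lutidine, CH2Cl2, 0 °C; then pH 5 phosphate buffer
Reagents that add atoms: none
Why: Silyl triflate activates the ester carbonyl and the tert-butyl group leaves as isobutene with lutidine as proton acceptor; the silyl ester and silyl enol ether are hydrolysed on work-up. No free protic acid is present, so the isopropenylcyclobutane and the prenyl–enol pair are spared.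

## Compound list

1 | 3,3-dimethylcyclobutane-1-carboxylic acid | CC1(C)CC(C1)C(=O)O | starting material
2 | 2,3,5,6-tetrafluoro-4-(trifluoromethyl)aniline | Nc1c(F)c(F)c(C(F)(F)F)c(F)c1F | starting material
3 | 3,3-dimethylcyclobutane-1-carbonyl chloride | CC1(C)CC(C1)C(=O)Cl | intermediate (not isolated)
4 | N-[2,3,5,6-tetrafluoro-4-(trifluoromethyl)phenyl]-3,3-dimethylcyclobutane-1-carboxamide | CC1(C)CC(C1)C(=O)Nc1c(F)c(F)c(C(F)(F)F)c(F)c1F | intermediate
5 | 4,4,5,5-tetramethyl-2-(prop-1-en-2-yl)-1,3,2-dioxaborolane | CC(=C)B1OC(C)(C)C(C)(C)O1 | starting material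
6 | (1S,2R)-3,3-dimethyl-2-(prop-1-en-2-yl)-N-[2,3,5,6-tetrafluoro-4-(trifluoromethyl)phenyl]cyclobutane-1-carboxamide (cis) | C=C(C)[C@H]1[C@@H](C(=O)Nc2c(F)c(F)c(C(F)(F)F)c(F)c2F)CC1(C)C | intermediate
7 | tert-butyl N-[(1S,2R)-3,3-dimethyl-2-(prop-1-en-2-yl)cyclobutane-1-carbonyl]-N-[2,3,5,6-tetrafluoro-4-(trifluoromethyl)phenyl]carbamate | C=C(C)[C@H]1[C@@H](C(=O)N(C(=O)OC(C)(C)C)c2c(F)c(F)c(C(F)(F)F)c(F)c2F)CC1(C)C | intermediate
8 | methyl (1S,2R)-3,3-dimethyl-2-(prop-1-en-2-yl)cyclobutane-1-carboxylate (cis) | C=C(C)[C@H]1[C@@H](C(=O)OC)CC1(C)C | intermediate (not isolated)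
9 | methyl (1R,2R)-3,3-dimethyl-2-(prop-1-en-2-yl)cyclobutane-1-carboxylate (trans) | C=C(C)[C@H]1[C@H](C(=O)OC)CC1(C)C | intermediate
10 | [(1R,2R)-3,3-dimethyl-2-(prop-1-en-2-yl)cyclobutyl]methanol | C=C(C)[C@H]1[C@H](CO)CC1(C)C | intermediate
11 | (2R,3R)-3-(iodomethyl)-1,1-dimethyl-2-(prop-1-en-2-yl)cyclobutane | C=C(C)[C@H]1[C@H](CI)CC1(C)C | intermediate
12 | lithium acetylide–ethane-1,2-diamine complex | [Li+].[C-]#C.NCCN | starting material
13 | (2R,3R)-1,1-dimethyl-2-(prop-1-en-2-yl)-3-(prop-2-yn-1-yl)cyclobutane | C=C(C)[C@H]1[C@H](CC#C)CC1(C)C | intermediate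
14 | lithium 3-[(1S,2R)-3,3-dimethyl-2-(prop-1-en-2-yl)cyclobutyl]prop-1-yn-1-olate | C=C(C)[C@H]1[C@H](CC#C[O-])CC1(C)C.[Li+] | intermediate (not isolated)
15 | ({3-[(1S,2R)-3,3-dimethyl-2-(prop-1-en-2-yl)cyclobutyl]prop-1-yn-1-yl}oxy)tri(propan-2-yl)silane | C=C(C)[C@H]1[C@H](CC#CO[Si](C(C)C)(C(C)C)C(C)C)CC1(C)C | intermediate
16 | ketene (ethenone), generated from acetone | C=C=O | starting material
17 | 2-{[(1S,2R)-3,3-dimethyl-2-(prop-1-en-2-yl)cyclobutyl]methyl}-3-{[tri(propan-2-yl)silyl]oxy}cyclobut-2-en-1-one | C=C(C)[C@H]1[C@H](CC2=C(O[Si](C(C)C)(C(C)C)C(C)C)CC2=O)CC1(C)C | intermediate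
18 | (4S)-4-benzyl-1,3-oxazolidin-2-one | O=C1N[C@@H](Cc2ccccc2)CO1 | starting material
19 | pentanoyl chloride | CCCCC(=O)Cl | starting material
20 | (4S)-4-benzyl-3-pentanoyl-1,3-oxazolidin-2-one | CCCCC(=O)N1[C@@H](Cc2ccccc2)COC1=O | intermediate
21 | tert-butyl bromoacetate | CC(C)(C)OC(=O)CBr | starting material
22 | tert-butyl (3R)-3-[(4S)-4-benzyl-2-oxo-1,3-oxazolidine-3-carbonyl]hexanoate | CCC[C@H](CC(=O)OC(C)(C)C)C(=O)N1[C@@H](Cc2ccccc2)COC1=O | intermediate
23 | tert-butyl (3R)-3-(hydroxymethyl)hexanoate | CCC[C@H](CC(=O)OC(C)(C)C)CO | intermediate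
24 | tert-butyl (3R)-3-formylhexanoate | CCC[C@H](CC(=O)OC(C)(C)C)C=O | intermediate
25 | dimethyl (1-diazo-2-oxopropyl)phosphonate | CC(=O)C(=[N+]=[N-])P(=O)(OC)OC | starting material
26 | tert-butyl (3R)-3-ethynylhexanoate | CCC[C@H](CC(=O)OC(C)(C)C)C#C | intermediate
27 | lithium (3R)-5-tert-butoxy-5-oxo-3-propylpent-1-yn-1-olate | CCC[C@H](CC(=O)OC(C)(C)C)C#C[O-].[Li+] | intermediate (not isolated)
28 | tert-butyl (3R)-3-propyl-5-{[tri(propan-2-yl)silyl]oxy}pent-4-ynoate | CCC[C@H](CC(=O)OC(C)(C)C)C#CO[Si](C(C)C)(C(C)C)C(C)C | intermediate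
29 | 2-{[(1S,2R)-3,3-dimethyl-2-(prop-1-en-2-yl)cyclobutyl]methyl}-3-{[tri(propan-2-yl)silyl]oxy}buta-1,3-dien-1-one | C=C(C)[C@H]1[C@H](CC(=C=O)C(=C)O[Si](C(C)C)(C(C)C)C(C)C)CC1(C)C | intermediate (not isolated)
30 | tert-butyl (3R)-3-[3-{[(1S,2R)-3,3-dimethyl-2-(prop-1-en-2-yl)cyclobutyl]methyl}-4-oxo-2-{[tri(propan-2-yl)silyl]oxy}-3-(1-{[tri(propan-2-yl)silyl]oxy}ethenyl)cyclobut-1-en-1-yl]hexanoate (both epimers at the ring quaternary carbon) | C=C(C)[C@H]1[C@H](CC2(C(=C)O[Si](C(C)C)(C(C)C)C(C)C)C(=O)C([C@H](CCC)CC(=O)OC(C)(C)C)=C2O[Si](C(C)C)(C(C)C)C(C)C)CC1(C)C | intermediate (not isolated)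
31 | tert-butyl (3R)-3-[(3E)-4-{[(1S,2R)-3,3-dimethyl-2-(prop-1-en-2-yl)cyclobutyl]methyl}-1-oxo-3,5-bis{[tri(propan-2-yl)silyl]oxy}hexa-1,3,5-trien-2-yl]hexanoate (ketene and siloxyvinyl group cis) | C=C(C)[C@H]1[C@H](C\C(C(=C)O[Si](C(C)C)(C(C)C)C(C)C)=C(/O[Si](C(C)C)(C(C)C)C(C)C)C(=C=O)[C@H](CCC)CC(=O)OC(C)(C)C)CC1(C)C | intermediate (not isolated)
32 | tert-butyl (3R)-3-[3-{[(1S,2R)-3,3-dimethyl-2-(prop-1-en-2-yl)cyclobutyl]methyl}-6-oxo-2,4-bis{[tri(propan-2-yl)silyl]oxy}cyclohexa-1,3-dien-1-yl]hexanoate | C=C(C)[C@H]1[C@H](CC2=C(O[Si](C(C)C)(C(C)C)C(C)C)CC(=O)C([C@H](CCC)CC(=O)OC(C)(C)C)=C2O[Si](C(C)C)(C(C)C)C(C)C)CC1(C)C | intermediate (not isolated)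
33 | tert-butyl (3R)-3-[3-{[(1S,2R)-3,3-dimethyl-2-(prop-1-en-2-yl)cyclobutyl]methyl}-6-hydroxy-2,4-bis{[tri(propan-2-yl)silyl]oxy}phenyl]hexanoate | C=C(C)[C@H]1[C@H](Cc2c(O[Si](C(C)C)(C(C)C)C(C)C)cc(O)c([C@H](CCC)CC(=O)OC(C)(C)C)c2O[Si](C(C)C)(C(C)C)C(C)C)CC1(C)C | intermediate
34 | 3-methylbut-2-enoyl chloride | CC(C)=CC(=O)Cl | starting material
35 | tert-butyl (3R)-3-[3-{[(1S,2R)-3,3-dimethyl-2-(prop-1-en-2-yl)cyclobutyl]methyl}-6-[(3-methylbut-2-enoyl)oxy]-2,4-bis{[tri(propan-2-yl)silyl]oxy}phenyl]hexanoate | C=C(C)[C@H]1[C@H](Cc2c(O[Si](C(C)C)(C(C)C)C(C)C)cc(OC(=O)C=C(C)C)c([C@H](CCC)CC(=O)OC(C)(C)C)c2O[Si](C(C)C)(C(C)C)C(C)C)CC1(C)C | intermediate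
36 | tert-butyl (3R)-3-[3-{[(1S,2R)-3,3-dimethyl-2-(prop-1-en-2-yl)cyclobutyl]methyl}-6-hydroxy-5-(3-methylbut-2-enoyl)-2,4-bis{[tri(propan-2-yl)silyl]oxy}phenyl]hexanoate | C=C(C)[C@H]1[C@H](Cc2c(O[Si](C(C)C)(C(C)C)C(C)C)c(C(=O)C=C(C)C)c(O)c([C@H](CCC)CC(=O)OC(C)(C)C)c2O[Si](C(C)C)(C(C)C)C(C)C)CC1(C)C | intermediate (not isolated)
37 | tert-butyl (3R)-3-[6-{[(1S,2R)-3,3-dimethyl-2-(prop-1-en-2-yl)cyclobutyl]methyl}-2,2-dimethyl-4-oxo-5,7-bis{[tri(propan-2-yl)silyl]oxy}-3,4-dihydro-2H-chromen-8-yl]hexanoate | C=C(C)[C@H]1[C@H](Cc2c(O[Si](C(C)C)(C(C)C)C(C)C)c3C(=O)CC(C)(C)Oc3c([C@H](CCC)CC(=O)OC(C)(C)C)c2O[Si](C(C)C)(C(C)C)C(C)C)CC1(C)C | intermediate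
38 | tert-butyl (3R)-3-[6-{[(1S,2R)-3,3-dimethyl-2-(prop-1-en-2-yl)cyclobutyl]methyl}-5,7-dihydroxy-2,2-dimethyl-4-oxo-3,4-dihydro-2H-chromen-8-yl]hexanoate | C=C(C)[C@H]1[C@H](Cc2c(O)c3C(=O)CC(C)(C)Oc3c([C@H](CCC)CC(=O)OC(C)(C)C)c2O)CC1(C)C | intermediate
39 | tert-butyl 3-methylbut-2-en-1-yl carbonate | CC(C)=CCOC(=O)OC(C)(C)C | starting material
40 | tert-butyl (3R)-3-[(6R)-6-{[(1S,2R)-3,3-dimethyl-2-(prop-1-en-2-yl)cyclobutyl]methyl}-5-hydroxy-2,2-dimethyl-6-(3-methylbut-2-en-1-yl)-4,7-dioxo-3,4,6,7-tetrahydro-2H-chromen-8-yl]hexanoate | C=C(C)[C@H]1[C@H](C[C@]2(CC=C(C)C)C(=O)C([C@H](CCC)CC(=O)OC(C)(C)C)=C3OC(C)(C)CC(=O)C3=C2O)CC1(C)C | intermediate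
41 | trimethylsilyl (3R)-3-[(6R)-6-{[(1S,2R)-3,3-dimethyl-2-(prop-1-en-2-yl)cyclobutyl]methyl}-2,2-dimethyl-6-(3-methylbut-2-en-1-yl)-4,7-dioxo-5-[(trimethylsilyl)oxy]-3,4,6,7-tetrahydro-2H-chromen-8-yl]hexanoate (enol ether drawn at O5) | C=C(C)[C@H]1[C@H](C[C@]2(CC=C(C)C)C(=O)C([C@H](CCC)CC(=O)O[Si](C)(C)C)=C3OC(C)(C)CC(=O)C3=C2O[Si](C)(C)C)CC1(C)C | intermediate (not isolated)
42 | (3R)-3-[(6R)-6-{[(1S,2R)-3,3-dimethyl-2-(prop-1-en-2-yl)cyclobutyl]methyl}-5-hydroxy-2,2-dimethyl-6-(3-methylbut-2-en-1-yl)-4,7-dioxo-3,4,6,7-tetrahydro-2H-chromen-8-yl]hexanoic acid | C=C(C)[C@H]1[C@H](C[C@]2(CC=C(C)C)C(=O)C([C@H](CCC)CC(=O)O)=C3OC(C)(C)CC(=O)C3=C2O)CC1(C)C | target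

## Step count and least certain steps

Total: 21 steps. Longest linear sequence: 15 steps (steps 1–9, then 16–21). The side-chain branch (steps 10–15, six steps) joins at step 16.

**Step 16 (key step).**
- Risk: the siloxy group of 17 conjugates with the carbonyl and may slow the ring opening. At the higher temperature then needed, the vinylketene may be intercepted by its own isopropenyl group (ene reaction or [2+2]) or may acylate the product phenol.
- Fallback: exchange the roles of the partners, so that the ketene forms on the fragment that has no alkene. It sets out from alkyne 26 and returns to the route at phenol 33.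
 - Alkyne 26 is oxidised as in step 15 but trapped with t-BuMe2SiOTf to give tert-butyl (3R)-5-{[tert-butyl(dimethyl)silyl]oxy}-3-propylpent-4-ynoate F1.
 - Ketene 16 converts F1 into tert-butyl (3R)-3-(2-{[tert-butyl(dimethyl)silyl]oxy}-4-oxocyclobut-1-en-1-yl)hexanoate F2.
 - Heating F2 with siloxyalkyne 15 should give the isomeric phenol with free O5, tert-butyl (3R)-3-[6-{[tert-butyl(dimethyl)silyl]oxy}-3-{[(1S,2R)-3,3-dimethyl-2-(prop-1-en-2-yl)cyclobutyl]methyl}-4-hydroxy-2-{[tri(propan-2-yl)silyl]oxy}phenyl]hexanoate F3.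
 - Silylation of O5 (i-Pr3SiOTf, 2,6-lutidine) gives the tris-silyl ether F4.
 - Selective removal of the less hindered, more labile tert-butyldimethylsilyl group at O8a (KHF2, MeOH) gives 33.

**Step 2.**
- Risk: slow C–H cleavage at a methylene next to a quaternary carbon, slow transfer of the α-branched alkenyl group with protodeboronation, or weak discrimination of the enantiotopic methylenes.
- Fallback: ring contraction. It sets out from commercial 4,4-dimethylcyclopent-2-en-1-one and boronate 5 and returns at ester 9.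
 - Hayashi–Miyaura addition (Rh(acac)(C2H4)2, BINAP antipode chosen for the (4R) ketone, aqueous KOH, dioxane) gives (4R)-3,3-dimethyl-4-(prop-1-en-2-yl)cyclopentan-1-one F5.
 - Kinetic enolisation away from the neopentyl methylene (LiN(SiMe3)2) and acylation with CF3CO2CH2CF3 gives (3R)-4,4-dimethyl-3-(prop-1-en-2-yl)-2-(trifluoroacetyl)cyclopentan-1-one F6.
 - Deacylative diazo transfer (MsN3, Et3N) gives (3R)-2-diazo-4,4-dimethyl-3-(prop-1-en-2-yl)cyclopentan-1-one F7.
 - Photolysis in methanol (Wolff rearrangement) gives esters 8 and 9, which NaOMe equilibrates to 9.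

**Step 20.**
- Risk: poor facial selectivity at C6, because the existing stereocentres are remote and the two flanks of the nucleophile are similar; competing attack through C8 or at the substituted allyl terminus.
- Fallback: from 38 to 40, alkylative dearomatisation as an ion-pair SN2 reaction. Prenyl bromide, a Cinchona-derived N-benzyl quaternary ammonium bromide, CsOH·H2O, toluene, −40 °C, is an asymmetric phase-transfer alkylation of the type known for acylphloroglucinols. It makes no compound outside the list (F0).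

**Step 18.**
- Risk: escape of the acyl radical from the solvent cage, giving back phenol 33, and photodeconjugation of the unsaturated ester, both lowering the mass balance.
- Fallback: a ground-state ortho-acylation in stages, setting out from 33 and returning at 37.
 - Magnesium-mediated ortho-formylation (MgCl2, Et3N, paraformaldehyde, MeCN, reflux) gives tert-butyl (3R)-3-[3-{[(1S,2R)-3,3-dimethyl-2-(prop-1-en-2-yl)cyclobutyl]methyl}-5-formyl-6-hydroxy-2,4-bis{[tri(propan-2-yl)silyl]oxy}phenyl]hexanoate F8.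
 - 2-Methylprop-1-enylmagnesium bromide (two equivalents, −78 °C) gives the allylic alcohol tert-butyl (3R)-3-[3-{[(1S,2R)-3,3-dimethyl-2-(prop-1-en-2-yl)cyclobutyl]methyl}-6-hydroxy-5-(1-hydroxy-3-methylbut-2-en-1-yl)-2,4-bis{[tri(propan-2-yl)silyl]oxy}phenyl]hexanoate F9.
 - MnO2 oxidation gives enone 36, which DBU closes to 37.

**Step 21.**
- Risk: cationic side reactions under the silyl triflate (closure of the prenyl group onto the enol oxygen, rearrangement of the isopropenylcyclobutane), or incomplete cleavage.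
- Fallback: exchange the ester while the ring is still aromatic and finish with a neutral hydrolysis. It sets out from 37 and returns at 42.
 - Me3SiOTf and 2,6-lutidine on the robust arene 37 give (3R)-3-[6-{[(1S,2R)-3,3-dimethyl-2-(prop-1-en-2-yl)cyclobutyl]methyl}-2,2-dimethyl-4-oxo-5,7-bis{[tri(propan-2-yl)silyl]oxy}-3,4-dihydro-2H-chromen-8-yl]hexanoic acid F10.
 - Me3SiCHN2 in MeOH and toluene gives its methyl ester F11.
 - Desilylation as in step 19 gives methyl (3R)-3-[6-{[(1S,2R)-3,3-dimethyl-2-(prop-1-en-2-yl)cyclobutyl]methyl}-5,7-dihydroxy-2,2-dimethyl-4-oxo-3,4-dihydro-2H-chromen-8-yl]hexanoate F12.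
 - Prenylation as in step 20 gives methyl (3R)-3-[(6R)-6-{[(1S,2R)-3,3-dimethyl-2-(prop-1-en-2-yl)cyclobutyl]methyl}-5-hydroxy-2,2-dimethyl-6-(3-methylbut-2-en-1-yl)-4,7-dioxo-3,4,6,7-tetrahydro-2H-chromen-8-yl]hexanoate F13.
 - Me3SnOH in 1,2-dichloroethane at 70 °C hydrolyses F13 to 42.

## Further compounds

F1 | step 16 | tert-butyl (3R)-5-{[tert-butyl(dimethyl)silyl]oxy}-3-propylpent-4-ynoate | CCC[C@H](CC(=O)OC(C)(C)C)C#CO[Si](C)(C)C(C)(C)C
F2 | step 16 | tert-butyl (3R)-3-(2-{[tert-butyl(dimethyl)silyl]oxy}-4-oxocyclobut-1-en-1-yl)hexanoate | CCC[C@H](CC(=O)OC(C)(C)C)C1=C(O[Si](C)(C)C(C)(C)C)CC1=O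
F3 | step 16 | tert-butyl (3R)-3-[6-{[tert-butyl(dimethyl)silyl]oxy}-3-{[(1S,2R)-3,3-dimethyl-2-(prop-1-en-2-yl)cyclobutyl]methyl}-4-hydroxy-2-{[tri(propan-2-yl)silyl]oxy}phenyl]hexanoate | C=C(C)[C@H]1[C@H](Cc2c(O)cc(O[Si](C)(C)C(C)(C)C)c([C@H](CCC)CC(=O)OC(C)(C)C)c2O[Si](C(C)C)(C(C)C)C(C)C)CC1(C)C
F4 | step 16 | tert-butyl (3R)-3-[6-{[tert-butyl(dimethyl)silyl]oxy}-3-{[(1S,2R)-3,3-dimethyl-2-(prop-1-en-2-yl)cyclobutyl]methyl}-2,4-bis{[tri(propan-2-yl)silyl]oxy}phenyl]hexanoate | C=C(C)[C@H]1[C@H](Cc2c(O[Si](C(C)C)(C(C)C)C(C)C)cc(O[Si](C)(C)C(C)(C)C)c([C@H](CCC)CC(=O)OC(C)(C)C)c2O[Si](C(C)C)(C(C)C)C(C)C)CC1(C)C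
F5 | step 2 | (4R)-3,3-dimethyl-4-(prop-1-en-2-yl)cyclopentan-1-one | C=C(C)[C@H]1CC(=O)CC1(C)C
F6 | step 2 | (3R)-4,4-dimethyl-3-(prop-1-en-2-yl)-2-(trifluoroacetyl)cyclopentan-1-one | C=C(C)[C@H]1C(C(=O)C(F)(F)F)C(=O)CC1(C)C
F7 | step 2 | (3R)-2-diazo-4,4-dimethyl-3-(prop-1-en-2-yl)cyclopentan-1-one | C=C(C)[C@H]1C(=[N+]=[N-])C(=O)CC1(C)C
F0 | step 20 | none | none
F8 | step 18 | tert-butyl (3R)-3-[3-{[(1S,2R)-3,3-dimethyl-2-(prop-1-en-2-yl)cyclobutyl]methyl}-5-formyl-6-hydroxy-2,4-bis{[tri(propan-2-yl)silyl]oxy}phenyl]hexanoate | C=C(C)[C@H]1[C@H](Cc2c(O[Si](C(C)C)(C(C)C)C(C)C)c(C=O)c(O)c([C@H](CCC)CC(=O)OC(C)(C)C)c2O[Si](C(C)C)(C(C)C)C(C)C)CC1(C)C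
F9 | step 18 | tert-butyl (3R)-3-[3-{[(1S,2R)-3,3-dimethyl-2-(prop-1-en-2-yl)cyclobutyl]methyl}-6-hydroxy-5-(1-hydroxy-3-methylbut-2-en-1-yl)-2,4-bis{[tri(propan-2-yl)silyl]oxy}phenyl]hexanoate (both carbinol epimers) | C=C(C)[C@H]1[C@H](Cc2c(O[Si](C(C)C)(C(C)C)C(C)C)c(C(O)C=C(C)C)c(O)c([C@H](CCC)CC(=O)OC(C)(C)C)c2O[Si](C(C)C)(C(C)C)C(C)C)CC1(C)C
F10 | step 21 | (3R)-3-[6-{[(1S,2R)-3,3-dimethyl-2-(prop-1-en-2-yl)cyclobutyl]methyl}-2,2-dimethyl-4-oxo-5,7-bis{[tri(propan-2-yl)silyl]oxy}-3,4-dihydro-2H-chromen-8-yl]hexanoic acid | C=C(C)[C@H]1[C@H](Cc2c(O[Si](C(C)C)(C(C)C)C(C)C)c3C(=O)CC(C)(C)Oc3c([C@H](CCC)CC(=O)O)c2O[Si](C(C)C)(C(C)C)C(C)C)CC1(C)C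
F11 | step 21 | methyl (3R)-3-[6-{[(1S,2R)-3,3-dimethyl-2-(prop-1-en-2-yl)cyclobutyl]methyl}-2,2-dimethyl-4-oxo-5,7-bis{[tri(propan-2-yl)silyl]oxy}-3,4-dihydro-2H-chromen-8-yl]hexanoate | C=C(C)[C@H]1[C@H](Cc2c(O[Si](C(C)C)(C(C)C)C(C)C)c3C(=O)CC(C)(C)Oc3c([C@H](CCC)CC(=O)OC)c2O[Si](C(C)C)(C(C)C)C(C)C)CC1(C)C
F12 | step 21 | methyl (3R)-3-[6-{[(1S,2R)-3,3-dimethyl-2-(prop-1-en-2-yl)cyclobutyl]methyl}-5,7-dihydroxy-2,2-dimethyl-4-oxo-3,4-dihydro-2H-chromen-8-yl]hexanoate | C=C(C)[C@H]1[C@H](Cc2c(O)c3C(=O)CC(C)(C)Oc3c([C@H](CCC)CC(=O)OC)c2O)CC1(C)C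
F13 | step 21 | methyl (3R)-3-[(6R)-6-{[(1S,2R)-3,3-dimethyl-2-(prop-1-en-2-yl)cyclobutyl]methyl}-5-hydroxy-2,2-dimethyl-6-(3-methylbut-2-en-1-yl)-4,7-dioxo-3,4,6,7-tetrahydro-2H-chromen-8-yl]hexanoate | C=C(C)[C@H]1[C@H](C[C@]2(CC=C(C)C)C(=O)C([C@H](CCC)CC(=O)OC)=C3OC(C)(C)CC(=O)C3=C2O)CC1(C)C
A1 | alternative 1 | (2R)-4-methyl-2-(prop-2-en-1-yloxy)pent-3-ene | C[C@@H](OCC=C)C=C(C)C
A2 | alternative 1 | (1R,2R,5R)-2,7,7-trimethyl-3-oxabicyclo[3.2.0]heptane | C[C@H]1OC[C@@H]2CC(C)(C)[C@H]12
A3 | alternative 2 | (3R)-2-diazo-4,4-dimethyl-3-(prop-1-en-2-yl)cyclopentan-1-one | C=C(C)[C@H]1C(=[N+]=[N-])C(=O)CC1(C)C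
A4 | alternative 2 | methyl (1R,2R)-3,3-dimethyl-2-(prop-1-en-2-yl)cyclobutane-1-carboxylate | C=C(C)[C@H]1[C@H](C(=O)OC)CC1(C)C
A5 | alternative 3 | methyl (2S)-2-{[(1S,2R)-3,3-dimethyl-2-(prop-1-en-2-yl)cyclobutyl]methyl}-4-(6,6-dimethyl-4-oxo-5,6-dihydro-4H-pyran-2-yl)-2-(3-methylbut-2-en-1-yl)-3-oxobutanoate | C=C(C)[C@H]1[C@H](C[C@@](CC=C(C)C)(C(=O)OC)C(=O)CC2=CC(=O)CC(C)(C)O2)CC1(C)C
A6 | alternative 3 | (6R)-6-{[(1S,2R)-3,3-dimethyl-2-(prop-1-en-2-yl)cyclobutyl]methyl}-5-hydroxy-2,2-dimethyl-6-(3-methylbut-2-en-1-yl)-2,3-dihydro-4H-chromene-4,7(6H)-dione | C=C(C)[C@H]1[C@H](C[C@]2(CC=C(C)C)C(=O)C=C3OC(C)(C)CC(=O)C3=C2O)CC1(C)C
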